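**Retrosynthetic overview**

1. Ring numbering: C1 (quaternary; CH3 and 4-methylpent-3-enyl), C2=C3 (E), C4 (acyloxy), C5–C6 (epoxide, CH3 on C5), C7, C8, C9 (CH2OH)=C10, C11. The strategy rests on the C1–C2 bond, which joins the all-carbon stereocentre C1 to the E-C2=C3 alkene inside the single eleven-membered carbocycle.
2. Target ⇒ macrocyclic tetraene 24: the ester, the C5–C6 epoxide (directed by C4–OH onto the ring-cis C5=C6) and the protecting groups are handled after ring formation.
3. 24 ⇒ acyclic 20 (tertiary C1 boronic ester, Z-C2 vinyl iodide): the ring, the only one made, is closed at boron as a twelve-membered borate and contracted across C1–C2 by a Zweifel-type 1,2-shift.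
4. 20 ⇒ C2–C3 by alkynylation of a Z-enal (sets C4), C5=C6 by Still–Gennari olefination, C9=C10 by Horner–Wadsworth–Emmons olefination, C1 by copper-catalysed enantioselective β-borylation of methyl geranate.

Key step: step 15

Assumptions on the chemistry:
- Methyl geranate is used as the pure (2E) isomer, because the (2Z) ester would give the opposite configuration at C1.
- In the two catalytic asymmetric steps (2 and 11) the ligand enantiomer is the one whose sense of induction gives the stated descriptor; in step 11 the antipode is used if the sense proves opposite.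
- Bpin = 4,4,5,5-tetramethyl-1,3,2-dioxaborolan-2-yl; TBDPS = tert-butyldiphenylsilyl; MOP = 2-methoxypropan-2-yl. The ring numbering above is used for all intermediates.

**Route**

Step 1
Reactants: 1 triethyl phosphonoacetate; 2 2-(2-bromoethyl)-1,3-dioxolane
Product: 3 ethyl 2-(diethoxyphosphoryl)-4-(1,3-dioxolan-2-yl)butanoate (racemic)
Conditions: NaH, DMF, 0 to 60 °C (excess 1)
Reagents that add atoms: none
Why: SN2 alkylation of the sodium salt of the phosphonoacetate by the primary bromide gives the α-branched olefination reagent carrying C9, C8, C7 and masked C6, and the excess of 1 should suppress dialkylation.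

Step 2
Reactants: 4 methyl (2E)-3,7-dimethylocta-2,6-dienoate (methyl geranate); 5 bis(pinacolato)diboron
Product: 6 methyl (3R)-3,7-dimethyl-3-(Bpin)oct-6-enoate
Conditions: CuCl (cat.), NaOtBu (cat.), 1-[2-(diphenylphosphino)ferrocenyl]ethyldicyclohexylphosphine (cat.; the Josiphos enantiomer that gives the drawn configuration), MeOH (2 equiv), THF, rt
Reagents that add atoms: none
Why: Copper-catalysed enantioselective conjugate borylation of a β,β-disubstituted enoate, in which the ligated Cu–Bpin species adds boron to the β-carbon (C1) on the face chosen by the ligand, the fixed E geometry letting it tell CH3 from the homoprenyl CH2, while methanol protonates the copper enolate and the isolated trisubstituted alkene stays untouched.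

Step 3
Reactants: 6 methyl (3R)-3,7-dimethyl-3-(Bpin)oct-6-enoate
Product: 7 (3R)-3,7-dimethyl-3-(Bpin)oct-6-enal
Conditions: iBu2AlH (1.1 equiv), CH2Cl2, −78 °C; aqueous potassium sodium tartrate; used crude
Reagents that add atoms: none
Why: Partial ester reduction stops at the aluminium hemiacetal at −78 °C and releases the aldehyde on work-up, the tertiary alkyl boronic ester being inert to the hydride at this temperature.

Step 4
Reactants: 7 (3R)-3,7-dimethyl-3-(Bpin)oct-6-enal; 3 ethyl 2-(diethoxyphosphoryl)-4-(1,3-dioxolan-2-yl)butanoate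
Product: 8 ethyl (2E,5R)-2-[2-(1,3-dioxolan-2-yl)ethyl]-5,9-dimethyl-5-(Bpin)deca-2,8-dienoate
Conditions: NaH, THF, 0 °C to rt
Reagents that add atoms: none
Why: Horner–Wadsworth–Emmons olefination of an α-alkyl phosphonoacetate should favour the (E)-enoate, with the ester trans to the neopentyl-like C11, which places C8 and C11 cis on C9=C10 as the target requires, any Z isomer being removed by chromatography.

Step 5
Reactants: 8 ethyl (2E,5R)-2-[2-(1,3-dioxolan-2-yl)ethyl]-5,9-dimethyl-5-(Bpin)deca-2,8-dienoate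
Product: 9 (2E,5R)-2-[2-(1,3-dioxolan-2-yl)ethyl]-5,9-dimethyl-5-(Bpin)deca-2,8-dien-1-ol
Conditions: iBu2AlH (2.5 equiv), CH2Cl2, −78 °C
Reagents that add atoms: none
Why: 1,2-Reduction of the enoate to the primary allylic alcohol, which becomes the C9 hydroxymethyl group, leaves the acetal and the boronic ester untouched.

Step 6
Reactants: 9 (2E,5R)-2-[2-(1,3-dioxolan-2-yl)ethyl]-5,9-dimethyl-5-(Bpin)deca-2,8-dien-1-ol
Product: 10 TBDPS ether of 9
Conditions: tBuPh2SiCl, imidazole, DMF, rt
Reagents that add atoms: tert-butyl(chloro)diphenylsilane, CC(C)(C)[Si](Cl)(c1ccccc1)c1ccccc1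
Why: Silylation of the primary allylic alcohol with a group chosen to survive acetal hydrolysis, the organolithium step and the later mild acid that frees C4–OH, so that it can be removed last by fluoride.

Step 7
Reactants: 10 TBDPS ether of 9
Product: 11 (4E,7R)-4-[(tert-butyldiphenylsilyloxy)methyl]-7,11-dimethyl-7-(Bpin)dodeca-4,10-dienal
Conditions: PPTS, acetone/H2O, reflux
Reagents that add atoms: water, O
Why: Acid-catalysed hydrolysis of the dioxolane frees the C6 aldehyde under conditions that a TBDPS ether and a tertiary pinacol boronic ester tolerate.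

Step 8
Reactants: 11 (4E,7R)-4-[(tert-butyldiphenylsilyloxy)methyl]-7,11-dimethyl-7-(Bpin)dodeca-4,10-dienal; 12 ethyl 2-[bis(2,2,2-trifluoroethoxy)phosphoryl]propanoate
Product: 13 ethyl (2Z,6E,9R)-6-[(tert-butyldiphenylsilyloxy)methyl]-2,9,13-trimethyl-9-(Bpin)tetradeca-2,6,12-trienoate
Conditions: KN(SiMe3)2, 18-crown-6, THF, −78 °C
Reagents that add atoms: none
Why: Still–Gennari olefination with the trifluoroethyl phosphonate under dissociating conditions is kinetically Z-selective, so C5=C6 is formed with C4 and C7 cis and the methyl group on C5.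

Step 9
Reactants: 13 ethyl (2Z,6E,9R)-6-[(tert-butyldiphenylsilyloxy)methyl]-2,9,13-trimethyl-9-(Bpin)tetradeca-2,6,12-trienoate
Product: 14 (2Z,6E,9R)-6-[(tert-butyldiphenylsilyloxy)methyl]-2,9,13-trimethyl-9-(Bpin)tetradeca-2,6,12-trien-1-ol
Conditions: iBu2AlH (2.5 equiv), CH2Cl2, −78 °C
Reagents that add atoms: none
Why: 1,2-Reduction of the Z-enoate gives the Z-allylic alcohol without loss of alkene geometry.

Step 10
Reactants: 14 (2Z,6E,9R)-6-[(tert-butyldiphenylsilyloxy)methyl]-2,9,13-trimethyl-9-(Bpin)tetradeca-2,6,12-trien-1-ol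
Product: 15 (2Z,6E,9R)-6-[(tert-butyldiphenylsilyloxy)methyl]-2,9,13-trimethyl-9-(Bpin)tetradeca-2,6,12-trienal
Conditions: Dess–Martin periodinane, NaHCO3, CH2Cl2, 0 °C; used at once
Reagents that add atoms: none
Why: Buffered Dess–Martin oxidation gives the Z-enal (C4 aldehyde) under neutral conditions in the cold, which should hold back Z to E isomerisation.

Step 11
Reactants: 15 (2Z,6E,9R)-6-[(tert-butyldiphenylsilyloxy)methyl]-2,9,13-trimethyl-9-(Bpin)tetradeca-2,6,12-trienal; 16 ethynyltrimethylsilane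
Product: 17 (3R,4Z,8E,11R)-8-[(tert-butyldiphenylsilyloxy)methyl]-4,11,15-trimethyl-11-(Bpin)-1-(trimethylsilyl)hexadeca-4,8,14-trien-1-yn-3-ol
Conditions: Me2Zn, ProPhenol ligand (20 mol%, enantiomer for Si-face addition), Ph3P=O (cat.), toluene, 4 °C
Reagents that add atoms: none
Why: Zinc–ProPhenol-catalysed enantioselective alkynylation, a method suited to α,β-unsaturated aldehydes, delivers the zinc acetylide to the Si face of the aldehyde under control of the dinuclear zinc catalyst and so sets C4 (the configuration to be checked by Mosher ester analysis).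

Step 12
Reactants: 17 (3R,4Z,8E,11R)-8-[(tert-butyldiphenylsilyloxy)methyl]-4,11,15-trimethyl-11-(Bpin)-1-(trimethylsilyl)hexadeca-4,8,14-trien-1-yn-3-ol
Product: 18 (3R,4Z,8E,11R)-8-[(tert-butyldiphenylsilyloxy)methyl]-1-iodo-4,11,15-trimethyl-11-(Bpin)hexadeca-4,8,14-trien-1-yn-3-ol
Conditions: N-iodosuccinimide, AgNO3 (cat.), DMF, rt, dark
Reagents that add atoms: N-iodosuccinimide, O=C1CCC(=O)N1I
Why: Silver-catalysed iododesilylation converts the alkynylsilane directly into the 1-iodoalkyne without touching the alkenes or the carbinol.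

Step 13
Reactants: 18 (3R,4Z,8E,11R)-8-[(tert-butyldiphenylsilyloxy)methyl]-1-iodo-4,11,15-trimethyl-11-(Bpin)hexadeca-4,8,14-trien-1-yn-3-ol
Product: 19 (1Z,3S,4Z,8E,11R)-8-[(tert-butyldiphenylsilyloxy)methyl]-1-iodo-4,11,15-trimethyl-11-(Bpin)hexadeca-1,4,8,14-tetraen-3-ol
Conditions: 2-nitrobenzenesulfonohydrazide, Et3N, THF/iPrOH, rt
Reagents that add atoms: none
Why: Diimide generated in the flask adds H2 syn to the iodoalkyne and gives the Z-vinyl iodide, trisubstituted alkenes being reduced far more slowly.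

Step 14
Reactants: 19 (1Z,3S,4Z,8E,11R)-8-[(tert-butyldiphenylsilyloxy)methyl]-1-iodo-4,11,15-trimethyl-11-(Bpin)hexadeca-1,4,8,14-tetraen-3-ol
Product: 20 MOP ether of 19 (acyclic C1 boronic ester with Z-C2 vinyl iodide)
Conditions: 2-methoxypropene, PPTS (cat.), CH2Cl2, 0 °C; Et3N quench
Reagents that add atoms: 2-methoxypropene, COC(C)=C
Why: Acid-catalysed addition of the alcohol to the enol ether gives a mixed acetal without a new stereocentre, chosen over a silyl ether because a silyl group on C4–O could migrate to C2 of the cis-alkenyllithium (retro-[1,4]-Brook shift) and because the acetal is later cleaved under conditions that spare the TBDPS ether.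

Step 15
Reactants: 20 MOP ether of 19 (acyclic C1 boronic ester with Z-C2 vinyl iodide)
Product: 24 (1S,2E,4S,5Z,9E)-9-[(tert-butyldiphenylsilyloxy)methyl]-4-(2-methoxypropan-2-yloxy)-1,5-dimethyl-1-(4-methylpent-3-enyl)cycloundeca-2,5,9-triene, via alkenyllithium 21 (not isolated), via cyclic lithium borate 22 (not isolated), via beta-iodo boronate 23 (not isolated)
Conditions: tBuLi (2.05 equiv), THF/Et2O, −78 °C, about 1 mM; then I2, THF, −78 °C; then NaOMe, MeOH, −78 °C to rt
Reagents that add atoms: none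
Why: Proposed new method: tBuLi should exchange the C2 iodide faster than it adds to the hindered tertiary boronic ester, and the Z-alkenyllithium 21 then attacks the trigonal boron of its own chain to give the twelve-membered cyclic borate 22 (first ring closure, by C2–B bond formation at an unhindered Lewis-acidic atom); iodine forms an iodonium ion on C2=C3 and C1, the only carbon ligand on boron besides the alkenyl group, migrates from boron to C2 anti to iodine, which contracts the boracycle to the eleven-membered carbocycle 23 (second closure, by 1,2-metallate shift, forming C1–C2). Methoxide then induces anti elimination of boron and iodine, which inverts the alkene geometry, so the ring-cis alkenyl unit emerges as the E-C2=C3 alkene of 24. The closest known reaction is the intermolecular Zweifel olefination of enantioenriched tertiary pinacol boronic esters with alkenyllithiums; the intramolecular, ring-contracting form has not been shown. The quaternary stereocentre C1 is carried over with retention, because the 1,2-shift is stereospecific at the migrating carbon, and C4 is not touched. The step needs intramolecular borate formation to beat oligomerisation, which high dilution and the fold imposed by the three ring-cis alkenes (C2=C3, C5=C6, C9=C10) should favour, and it needs the alkenyllithium to persist until it reaches boron, which the acetal on C4–O secures because it cannot migrate to C2 and holds lithium by chelation.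

Step 16
Reactants: 24 (1S,2E,4S,5Z,9E)-9-[(tert-butyldiphenylsilyloxy)methyl]-4-(2-methoxypropan-2-yloxy)-1,5-dimethyl-1-(4-methylpent-3-enyl)cycloundeca-2,5,9-triene
Product: 25 (1S,2E,4S,5Z,9E)-9-[(tert-butyldiphenylsilyloxy)methyl]-1,5-dimethyl-1-(4-methylpent-3-enyl)cycloundeca-2,5,9-trien-4-ol
Conditions: PPTS (cat.), MeOH, 0 °C
Reagents that add atoms: none
Why: Acid-catalysed transacetalisation to methanol removes the MOP group within minutes in the cold, under conditions too mild to cleave the TBDPS ether or to ionise the bis-allylic carbinol.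

Step 17
Reactants: 25 (1S,2E,4S,5Z,9E)-9-[(tert-butyldiphenylsilyloxy)methyl]-1,5-dimethyl-1-(4-methylpent-3-enyl)cycloundeca-2,5,9-trien-4-ol
Product: 26 (1S,2E,4S,5S,6R,9E)-9-[(tert-butyldiphenylsilyloxy)methyl]-5,6-epoxy-1,5-dimethyl-1-(4-methylpent-3-enyl)cycloundeca-2,9-dien-4-ol
Conditions: VO(acac)2 (cat.), tBuOOH, CH2Cl2, 0 °C
Reagents that add atoms: tert-butyl hydroperoxide, CC(C)(C)OO
Why: Hydroxyl-directed vanadium-catalysed epoxidation, in which the vanadate ester of C4–OH delivers oxygen to the more nucleophilic trisubstituted C5=C6 (not to the hindered E-C2=C3 or the two undirected alkenes) on the face syn to the C4–O bond, the sense known for Z-cycloalkenols of medium rings where the ring carbon C3 stands perpendicular to the alkene on the inner face, C4–O lies near the alkene plane and C4–H eclipses the C5 methyl group, so that C5 and C6 are set cis to the carbinol oxygen as in the target.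

Step 18
Reactants: 26 (1S,2E,4S,5S,6R,9E)-9-[(tert-butyldiphenylsilyloxy)methyl]-5,6-epoxy-1,5-dimethyl-1-(4-methylpent-3-enyl)cycloundeca-2,9-dien-4-ol; 27 3-methylbut-2-enoyl chloride
Product: 28 (1S,2E,4S,5R,6R,9E)-9-[(tert-butyldiphenylsilyloxy)methyl]-5,6-epoxy-1,5-dimethyl-1-(4-methylpent-3-enyl)cycloundeca-2,9-dien-4-yl 3-methylbut-2-enoate
Conditions: pyridine, DMAP (cat.), CH2Cl2, 0 °C to rt
Reagents that add atoms: none
Why: DMAP-catalysed acylation of the secondary alcohol, with pyridine in place of a trialkylamine so that the acid chloride is not deconjugated through its vinylketene.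

Step 19
Reactants: 28 (1S,2E,4S,5R,6R,9E)-9-[(tert-butyldiphenylsilyloxy)methyl]-5,6-epoxy-1,5-dimethyl-1-(4-methylpent-3-enyl)cycloundeca-2,9-dien-4-yl 3-methylbut-2-enoate
Product: 29 (1S,2E,4S,5R,6R,9E)-5,6-epoxy-9-(hydroxymethyl)-1,5-dimethyl-1-(4-methylpent-3-enyl)cycloundeca-2,9-dien-4-yl 3-methylbut-2-enoate (CNP0318149.1)
Conditions: Bu4NF, AcOH (1:1), THF, 0 °C to rt
Reagents that add atoms: none
Why: Fluoride cleavage of the primary silyl ether, buffered with acetic acid so that neither the ester nor the epoxide meets a free alkoxide.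

**Compound list**

1 | triethyl phosphonoacetate | CCOC(=O)CP(=O)(OCC)OCC | starting material
2 | 2-(2-bromoethyl)-1,3-dioxolane | BrCCC1OCCO1 | starting material
3 | ethyl 2-(diethoxyphosphoryl)-4-(1,3-dioxolan-2-yl)butanoate (racemic) | CCOC(=O)C(CCC1OCCO1)P(=O)(OCC)OCC | intermediate
4 | methyl (2E)-3,7-dimethylocta-2,6-dienoate (methyl geranate) | COC(=O)/C=C(C)/CCC=C(C)C | starting material
5 | bis(pinacolato)diboron | CC1(C)OB(OC1(C)C)B1OC(C)(C)C(C)(C)O1 | starting material
6 | methyl (3R)-3,7-dimethyl-3-(Bpin)oct-6-enoate | CC(C)=CCC[C@](C)(B1OC(C)(C)C(C)(C)O1)CC(=O)OC | intermediate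
7 | (3R)-3,7-dimethyl-3-(Bpin)oct-6-enal | CC(C)=CCC[C@](C)(B1OC(C)(C)C(C)(C)O1)CC=O | intermediate
8 | ethyl (2E,5R)-2-[2-(1,3-dioxolan-2-yl)ethyl]-5,9-dimethyl-5-(Bpin)deca-2,8-dienoate | CC(C)=CCC[C@](C)(B1OC(C)(C)C(C)(C)O1)C/C=C(C(=O)OCC)\CCC1OCCO1 | intermediate
9 | (2E,5R)-2-[2-(1,3-dioxolan-2-yl)ethyl]-5,9-dimethyl-5-(Bpin)deca-2,8-dien-1-ol | CC(C)=CCC[C@](C)(B1OC(C)(C)C(C)(C)O1)C/C=C(CO)\CCC1OCCO1 | intermediate
10 | TBDPS ether of 9 | CC(C)=CCC[C@](C)(B1OC(C)(C)C(C)(C)O1)C/C=C(CO[Si](c1ccccc1)(c1ccccc1)C(C)(C)C)\CCC1OCCO1 | intermediate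
11 | (4E,7R)-4-[(tert-butyldiphenylsilyloxy)methyl]-7,11-dimethyl-7-(Bpin)dodeca-4,10-dienal | CC(C)=CCC[C@](C)(B1OC(C)(C)C(C)(C)O1)C/C=C(CO[Si](c1ccccc1)(c1ccccc1)C(C)(C)C)\CCC=O | intermediate
12 | ethyl 2-[bis(2,2,2-trifluoroethoxy)phosphoryl]propanoate | CCOC(=O)C(C)P(=O)(OCC(F)(F)F)OCC(F)(F)F | starting material
13 | ethyl (2Z,6E,9R)-6-[(tert-butyldiphenylsilyloxy)methyl]-2,9,13-trimethyl-9-(Bpin)tetradeca-2,6,12-trienoate | CC(C)=CCC[C@](C)(B1OC(C)(C)C(C)(C)O1)C/C=C(CO[Si](c1ccccc1)(c1ccccc1)C(C)(C)C)\CC/C=C(C)\C(=O)OCC | intermediate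
14 | (2Z,6E,9R)-6-[(tert-butyldiphenylsilyloxy)methyl]-2,9,13-trimethyl-9-(Bpin)tetradeca-2,6,12-trien-1-ol | CC(C)=CCC[C@](C)(B1OC(C)(C)C(C)(C)O1)C/C=C(CO[Si](c1ccccc1)(c1ccccc1)C(C)(C)C)\CC/C=C(C)\CO | intermediate
15 | (2Z,6E,9R)-6-[(tert-butyldiphenylsilyloxy)methyl]-2,9,13-trimethyl-9-(Bpin)tetradeca-2,6,12-trienal | CC(C)=CCC[C@](C)(B1OC(C)(C)C(C)(C)O1)C/C=C(CO[Si](c1ccccc1)(c1ccccc1)C(C)(C)C)\CC/C=C(C)\C=O | intermediate
16 | ethynyltrimethylsilane | C#C[Si](C)(C)C | starting material
17 | (3R,4Z,8E,11R)-8-[(tert-butyldiphenylsilyloxy)methyl]-4,11,15-trimethyl-11-(Bpin)-1-(trimethylsilyl)hexadeca-4,8,14-trien-1-yn-3-ol | CC(C)=CCC[C@](C)(B1OC(C)(C)C(C)(C)O1)C/C=C(CO[Si](c1ccccc1)(c1ccccc1)C(C)(C)C)\CC/C=C(C)\[C@@H](O)C#C[Si](C)(C)C | intermediate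
18 | (3R,4Z,8E,11R)-8-[(tert-butyldiphenylsilyloxy)methyl]-1-iodo-4,11,15-trimethyl-11-(Bpin)hexadeca-4,8,14-trien-1-yn-3-ol | CC(C)=CCC[C@](C)(B1OC(C)(C)C(C)(C)O1)C/C=C(CO[Si](c1ccccc1)(c1ccccc1)C(C)(C)C)\CC/C=C(C)\[C@@H](O)C#CI | intermediate
19 | (1Z,3S,4Z,8E,11R)-8-[(tert-butyldiphenylsilyloxy)methyl]-1-iodo-4,11,15-trimethyl-11-(Bpin)hexadeca-1,4,8,14-tetraen-3-ol | CC(C)=CCC[C@](C)(B1OC(C)(C)C(C)(C)O1)C/C=C(CO[Si](c1ccccc1)(c1ccccc1)C(C)(C)C)\CC/C=C(C)\[C@@H](O)/C=C\I | intermediate
20 | MOP ether of 19: acyclic C1 (R) tertiary boronic ester with Z-C2 vinyl iodide, C4 (S) | CC(C)=CCC[C@](C)(B1OC(C)(C)C(C)(C)O1)C/C=C(CO[Si](c1ccccc1)(c1ccccc1)C(C)(C)C)\CC/C=C(C)\[C@@H](OC(C)(C)OC)/C=C\I | intermediate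
21 | Z-alkenyllithium from 20 (lithium on C2; not isolated) | CC(C)=CCC[C@](C)(B1OC(C)(C)C(C)(C)O1)C/C=C(CO[Si](c1ccccc1)(c1ccccc1)C(C)(C)C)\CC/C=C(C)\[C@@H](OC(C)(C)OC)/C=C\[Li] | intermediate
22 | twelve-membered cyclic lithium borate: boron bonded to C1, C2 and the pinacolate (not isolated) | CC(C)=CCC[C@@]1(C)C/C=C(CO[Si](c2ccccc2)(c2ccccc2)C(C)(C)C)\CC/C=C(C)\[C@@H](OC(C)(C)OC)/C=C\[B-]13OC(C)(C)C(C)(C)O3.[Li+] | intermediate
23 | eleven-membered carbocycle with Bpin on C2 and iodine on C3, anti adduct (not isolated; drawn for iodonium formation on one face of C2=C3, the other face gives the C2,C3 diastereomer and the same alkene) | CC(C)=CCC[C@@]1(C)C/C=C(CO[Si](c2ccccc2)(c2ccccc2)C(C)(C)C)\CC/C=C(C)\[C@@H](OC(C)(C)OC)[C@@H](I)[C@H]1B3OC(C)(C)C(C)(C)O3 | intermediate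
24 | (1S,2E,4S,5Z,9E)-9-[(tert-butyldiphenylsilyloxy)methyl]-4-(2-methoxypropan-2-yloxy)-1,5-dimethyl-1-(4-methylpent-3-enyl)cycloundeca-2,5,9-triene | CC(C)=CCC[C@]1(C)/C=C/[C@H](OC(C)(C)OC)/C(C)=C\CC/C(CO[Si](c2ccccc2)(c2ccccc2)C(C)(C)C)=C\C1 | intermediate
25 | (1S,2E,4S,5Z,9E)-9-[(tert-butyldiphenylsilyloxy)methyl]-1,5-dimethyl-1-(4-methylpent-3-enyl)cycloundeca-2,5,9-trien-4-ol | CC(C)=CCC[C@]1(C)/C=C/[C@H](O)/C(C)=C\CC/C(CO[Si](c2ccccc2)(c2ccccc2)C(C)(C)C)=C\C1 | intermediate
26 | (1S,2E,4S,5S,6R,9E)-9-[(tert-butyldiphenylsilyloxy)methyl]-5,6-epoxy-1,5-dimethyl-1-(4-methylpent-3-enyl)cycloundeca-2,9-dien-4-ol | CC(C)=CCC[C@]1(C)/C=C/[C@H](O)[C@]2(C)O[C@@H]2CC/C(CO[Si](c3ccccc3)(c3ccccc3)C(C)(C)C)=C\C1 | intermediate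
27 | 3-methylbut-2-enoyl chloride | CC(C)=CC(=O)Cl | starting material
28 | (1S,2E,4S,5R,6R,9E)-9-[(tert-butyldiphenylsilyloxy)methyl]-5,6-epoxy-1,5-dimethyl-1-(4-methylpent-3-enyl)cycloundeca-2,9-dien-4-yl 3-methylbut-2-enoate | CC(C)=CCC[C@]1(C)/C=C/[C@H](OC(=O)C=C(C)C)[C@]2(C)O[C@@H]2CC/C(CO[Si](c3ccccc3)(c3ccccc3)C(C)(C)C)=C\C1 | intermediate
29 | (1S,2E,4S,5R,6R,9E)-5,6-epoxy-9-(hydroxymethyl)-1,5-dimethyl-1-(4-methylpent-3-enyl)cycloundeca-2,9-dien-4-yl 3-methylbut-2-enoate (CNP0318149.1) | CC(C)=CCC[C@]1(C)/C=C/[C@H](OC(=O)C=C(C)C)[C@]2(C)O[C@@H]2CC/C(CO)=C\C1 | target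

**Step count**

Total: 19 steps. Longest linear sequence: 18 steps (4 to 29, steps 2 to 19); step 1 is a one-step side branch.

**Steps most likely to fail**

Step 15 (proposed new method). The risks are borate formation between chains instead of within one (oligomers), addition of tBuLi to boron in competition with the exchange, and quenching of the alkenyllithium before the twelve-membered borate closes. The fallback uses known chemistry and closes the ring at C4–C5 instead; it sets out from 10 and comes back at 25.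
- Intermolecular Zweifel olefination of 10 with the Z-alkenyllithium made from (Z)-1-iodo-3-(4-methoxybenzyloxy)prop-1-ene (I/C=C\COCc1ccc(OC)cc1; tBuLi, THF, −78 °C; then I2; then NaOMe) should give the E-allylic 4-methoxybenzyl ether F1, with C1–C2 formed and C1 retained.
- PPTS in wet acetone should free the C6 aldehyde F2.
- Stork–Zhao-type olefination with Ph3P=C(CH3)I should give the (Z)-2-iodoalk-2-ene F3.
- DDQ should remove the 4-methoxybenzyl group to give the allylic alcohol F4, and MnO2 should give the E-enal F5.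
- Nozaki–Hiyama–Kishi macrocyclisation (CrCl2, catalytic NiCl2, DMSO/THF, high dilution) should close the eleven-membered ring and give 25 together with its C4 epimer F6.
- The mixture is converged by MnO2 oxidation to the dienone F7 and Corey–Bakshi–Shibata reduction to 25.

Step 17. The risks are oxygen delivery to the face trans to the hydroxyl (the outcome expected if the ring holds C4–H rather than C4–O near the plane of C5=C6) and competing oxidation of the carbinol to the dienone. The fallback uses the epimeric alcohol as director and then an inverting esterification; it sets out from 25 and comes back at 28.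
- MnO2 oxidation of 25 to the dienone F7 and Corey–Bakshi–Shibata reduction with the antipodal catalyst should give the C4-epimeric alcohol F6.
- VO(acac)2/tBuOOH epoxidation of F6, now trans to the inverted hydroxyl, should place the epoxide on the required face and give the epoxy alcohol F8.
- Mitsunobu esterification of F8 with 3-methylbut-2-enoic acid (PPh3, diisopropyl azodicarboxylate) inverts C4 and gives 28.

Step 11. The risks are Z to E isomerisation of the enal 15 under the Lewis-acidic zinc conditions and weak enantiofacial control with a Z-configured, α-branched enal. The fallback sets C4 by ketone reduction and avoids the Z-enal; it sets out from 13 and comes back at 17.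
- Me3Al with MeNHOMe·HCl should convert the ester 13 into the Weinreb amide F9.
- LiC≡CSiMe3 (THF, −78 °C) should give the ynone F10.
- Noyori transfer hydrogenation (RuCl(p-cymene)(TsDPEN), iPrOH), with the catalyst enantiomer that gives the (3R)-carbinol, returns to 17.

**Further compounds**

F1 | step 15 | acyclic E-C2=C3 allylic 4-methoxybenzyl ether from intermolecular Zweifel olefination of 10 (C1 S; dioxolane at C6) | CC(C)=CCC[C@](C)(/C=C/COCc1ccc(OC)cc1)C/C=C(CO[Si](c1ccccc1)(c1ccccc1)C(C)(C)C)\CCC1OCCO1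
F2 | step 15 | C6 aldehyde from F1 | CC(C)=CCC[C@](C)(/C=C/COCc1ccc(OC)cc1)C/C=C(CO[Si](c1ccccc1)(c1ccccc1)C(C)(C)C)\CCC=O
F3 | step 15 | (Z)-2-iodoalk-2-ene (iodine on C5) from F2 | CC(C)=CCC[C@](C)(/C=C/COCc1ccc(OC)cc1)C/C=C(CO[Si](c1ccccc1)(c1ccccc1)C(C)(C)C)\CC/C=C(C)\I
F4 | step 15 | C4 allylic alcohol from F3 | CC(C)=CCC[C@](C)(/C=C/CO)C/C=C(CO[Si](c1ccccc1)(c1ccccc1)C(C)(C)C)\CC/C=C(C)\I
F5 | step 15 | E-enal (C4 aldehyde) with C5 vinyl iodide | CC(C)=CCC[C@](C)(/C=C/C=O)C/C=C(CO[Si](c1ccccc1)(c1ccccc1)C(C)(C)C)\CC/C=C(C)\I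
F6 | step 15 | C4 epimer of 25 | CC(C)=CCC[C@]1(C)/C=C/[C@@H](O)/C(C)=C\CC/C(CO[Si](c2ccccc2)(c2ccccc2)C(C)(C)C)=C\C1
F7 | step 15 | macrocyclic cross-conjugated dienone (C4 ketone) | CC(C)=CCC[C@]1(C)/C=C/C(=O)/C(C)=C\CC/C(CO[Si](c2ccccc2)(c2ccccc2)C(C)(C)C)=C\C1
F8 | step 17 | C4 epimer of 26 (epoxide on the required face, carbinol inverted) | CC(C)=CCC[C@]1(C)/C=C/[C@@H](O)[C@]2(C)O[C@@H]2CC/C(CO[Si](c3ccccc3)(c3ccccc3)C(C)(C)C)=C\C1
F9 | step 11 | Weinreb amide from 13 | CC(C)=CCC[C@](C)(B1OC(C)(C)C(C)(C)O1)C/C=C(CO[Si](c1ccccc1)(c1ccccc1)C(C)(C)C)\CC/C=C(C)\C(=O)N(C)OC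
F10 | step 11 | Z-alkenyl trimethylsilylethynyl ketone (C4 ketone) | CC(C)=CCC[C@](C)(B1OC(C)(C)C(C)(C)O1)C/C=C(CO[Si](c1ccccc1)(c1ccccc1)C(C)(C)C)\CC/C=C(C)\C(=O)C#C[Si](C)(C)C
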